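**Plan**

1. Labels: ring 1 is the dihydrofuran O1–C2–C3–C3a–C7a fused to benzo ring B (C4 styryl, C6 oxygen), with 4‑oxyphenyl ring C on C2. Ring 2 is the dihydrofuran O1'–C2'–C3'–C3a'–C7a' fused to benzo ring D, which sits on C3. Ring E (3,5‑dioxyphenyl) is on C3', ring F (4‑oxyphenyl) on C2', ring G is the styryl aryl group.
2. Cuts, in retrosynthetic order: the O‑protecting groups and the C4–vinyl bond (Suzuki–Miyaura); O1–C2 of ring 1; the C3=C2 alkene and the C3–ring B bond (aryl‑metal addition to a ketone, dehydration); the ring D–C3 bond (Weinreb ketone synthesis); C2'–C3' of ring 2 (carbene C–H insertion) and C3'–ring E (Grignard addition).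
3. Forward order: ring 2 is built first on a bromo‑ortho‑vanillin core; its bromide then joins the C3–C2 chain carrying ring C; ring B is added to give a triarylethene; ring 1 is closed; the Z‑styryl group comes last.
4. Enabling feature: C2 carries the 4‑oxyphenyl ring C, so a cation at C2 is a para‑quinone‑methide‑type ion. C3 is only a C–H between rings B and D, and ring B (with the C4 substituent traded for oxygen) has two equivalent oxygens ortho to C3a. Ring 1 is therefore the adduct of one of these hydroxyls across a C3=C2 double bond.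
5. Stereochemistry: C3' from a chiral Rh2 tetracarboxylate carbene insertion, C2' from acid equilibration to the trans ring; C3 from catalyst‑controlled protonation by a confined chiral Brønsted acid, C2 from trans ring closure; the Z alkene from a Z‑alkenylboronate coupled with retention.

Key step: step 12

Assumption: the catalyst antipode written in step 5 is taken to give the drawn configurations; if the sense of induction proves opposite, the mirror‑image catalyst is used. For step 12, the catalyst enantiomer that gives the (2S,3S) product 24 is chosen by trial.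

Shorthand in names: Ar2 = (2R,3R)-3-(3,5-dimethoxyphenyl)-7-methoxy-2-(4-methoxyphenyl)-2,3-dihydro-1-benzofuran-5-yl (the ring 2 unit, bonded through C5').

**Route**

Step 1
Reactants: 1 5-bromo-2-hydroxy-3-methoxybenzaldehyde; 2 4-methoxybenzyl chloride
Product: 3 5-bromo-3-methoxy-2-[(4-methoxybenzyl)oxy]benzaldehyde
Conditions: K2CO3, n-Bu4NI (cat.), DMF, 60 °C
Reagents that add atoms: none
Why: Williamson ether synthesis, in which the phenoxide of 1 (acidified by the ortho‑formyl group) displaces chloride from the benzylic halide and so installs the O–CH2 unit that supplies C2' and ring F.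

Step 2
Reactants: 3 5-bromo-3-methoxy-2-[(4-methoxybenzyl)oxy]benzaldehyde; 4 1-bromo-3,5-dimethoxybenzene
Product: 6 rac-{5-bromo-3-methoxy-2-[(4-methoxybenzyl)oxy]phenyl}(3,5-dimethoxyphenyl)methanol, via 3,5-dimethoxyphenylmagnesium bromide 5 (not isolated)
Conditions: 4, Mg, I2 (cat.), THF, 50 °C; then 3, THF, 0 °C; aqueous work-up
Reagents that add atoms: none
Why: Grignard addition of an aryl nucleophile to the aromatic aldehyde is fast at 0 °C, where the aryl bromide of 3 does not exchange, and the racemic carbinol centre is removed in step 3.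

Step 3
Reactants: 6 rac-{5-bromo-3-methoxy-2-[(4-methoxybenzyl)oxy]phenyl}(3,5-dimethoxyphenyl)methanol
Product: 7 {5-bromo-3-methoxy-2-[(4-methoxybenzyl)oxy]phenyl}(3,5-dimethoxyphenyl)methanone
Conditions: activated MnO2 (excess), CH2Cl2, rt
Reagents that add atoms: none
Why: Activated MnO2 oxidises the doubly benzylic alcohol to the benzophenone (benzylic alcohol oxidation) and leaves the benzyl ether and the aryl bromide untouched.

Step 4
Reactants: 7 {5-bromo-3-methoxy-2-[(4-methoxybenzyl)oxy]phenyl}(3,5-dimethoxyphenyl)methanone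
Product: 8 {5-bromo-3-methoxy-2-[(4-methoxybenzyl)oxy]phenyl}(3,5-dimethoxyphenyl)methanone hydrazone (E/Z mixture)
Conditions: N2H4·H2O (10 equiv), AcOH (cat.), EtOH, 80 °C
Reagents that add atoms: hydrazine hydrate, NN.O
Why: Condensation of the diaryl ketone with a large excess of hydrazine (hydrazone formation) gives the N‑unsubstituted hydrazone, the excess suppressing azine formation.

Step 5
Reactants: 8 {5-bromo-3-methoxy-2-[(4-methoxybenzyl)oxy]phenyl}(3,5-dimethoxyphenyl)methanone hydrazone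
Product: 10 (2S,3R)-5-bromo-3-(3,5-dimethoxyphenyl)-7-methoxy-2-(4-methoxyphenyl)-2,3-dihydro-1-benzofuran (cis), via diaryldiazomethane 9 (not isolated)
Conditions: activated MnO2, CH2Cl2, 0 °C, filtration; then Rh2(R-PTAD)4 (1 mol%), CH2Cl2, 0 °C
Reagents that add atoms: none
Why: Dehydrogenation of the hydrazone gives a diaryldiazomethane whose donor/donor Rh carbene inserts into the ether‑activated para‑methoxybenzylic C–H bond (intramolecular 1,5 C–H insertion), a reaction type known to give 2,3‑cis‑diaryl‑2,3‑dihydrobenzofurans with the absolute configuration dictated by the chiral carboxylate ligands, so C3' (R) is set by the catalyst and C2' (S) arises cis to it.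

Step 6
Reactants: 10 (2S,3R)-5-bromo-3-(3,5-dimethoxyphenyl)-7-methoxy-2-(4-methoxyphenyl)-2,3-dihydro-1-benzofuran
Product: 11 (2R,3R)-5-bromo-3-(3,5-dimethoxyphenyl)-7-methoxy-2-(4-methoxyphenyl)-2,3-dihydro-1-benzofuran (trans; Ar2–Br)
Conditions: CF3CO2H (10 equiv), CH2Cl2 (dilute), 0 °C → rt
Reagents that add atoms: none
Why: Acid‑mediated C2 epimerisation of a 2‑(4‑alkoxyphenyl)‑2,3‑dihydrobenzofuran, in which reversible ionisation of the C2'–O bond to a para‑methoxybenzylic cation and re‑closure under thermodynamic control give the trans ring, inverting C2' to R while C3' is not touched.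

Step 7
Reactants: 12 4-methoxyphenylacetyl chloride
Product: 13 N-methoxy-2-(4-methoxyphenyl)-N-methylacetamide
Conditions: MeNH(OMe)·HCl, Et3N, CH2Cl2, 0 °C → rt
Reagents that add atoms: N,O-dimethylhydroxylamine hydrochloride, CNOC.Cl
Why: Acylation of N,O‑dimethylhydroxylamine by the acid chloride (amide formation) gives the Weinreb amide needed for a single aryl addition.

Step 8
Reactants: 11 Ar2–Br; 13 N-methoxy-2-(4-methoxyphenyl)-N-methylacetamide
Product: 15 1-(Ar2)-2-(4-methoxyphenyl)ethan-1-one, via aryllithium Ar2–Li 14 (not isolated)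
Conditions: n-BuLi, THF, −78 °C; then 13, −78 → −20 °C; aqueous work-up
Reagents that add atoms: none
Why: Bromine–lithium exchange at −78 °C followed by Weinreb ketone synthesis, in which the aryllithium adds only once because the chelated tetrahedral adduct survives until work-up and the low temperature favours addition over deprotonation of the benzylic CH2, the ring 2 stereocentres not being involved.

Step 9
Reactants: 16 5-methoxybenzene-1,3-diol
Product: 17 1-methoxy-3,5-bis(methoxymethoxy)benzene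
Conditions: MeOCH2Cl, i-Pr2NEt, CH2Cl2, 0 °C → rt
Reagents that add atoms: chloromethyl methyl ether, COCCl
Why: Alkylation of both phenols with chloromethyl methyl ether under amine base (acetal protection) gives ethers that direct the metalation in step 10 and can later be removed without protic acid.

Step 10
Reactants: 17 1-methoxy-3,5-bis(methoxymethoxy)benzene; 15 1-(Ar2)-2-(4-methoxyphenyl)ethan-1-one
Product: 21 5-methoxy-2-[(Z)-1-(Ar2)-2-(4-methoxyphenyl)ethenyl]-1,3-bis(methoxymethoxy)benzene, via [4-methoxy-2,6-bis(methoxymethoxy)phenyl]lithium 18 (not isolated), via dichloro[4-methoxy-2,6-bis(methoxymethoxy)phenyl]cerium 19 (not isolated), via tertiary alcohol 20 (not isolated)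
Conditions: 17, n-BuLi, THF, 0 °C; anhydrous CeCl3, THF, −78 °C; then 15, −78 → −20 °C; aqueous work-up; crude 20, Burgess reagent, PhMe, 50 °C
Reagents that add atoms: none
Why: Directed ortho‑metalation takes place at the carbon flanked by the two OCH2OMe groups, transmetalation to the weakly basic organocerium reagent lets the aryl group add to the easily enolised benzyl ketone (organocerium 1,2‑addition), and Burgess dehydration of the tertiary benzylic alcohol under neutral conditions can only place the double bond between C3 and C2, expected mainly as the Z isomer with rings C and D trans (any E isomer is carried along because both converge in step 12).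

Step 11
Reactants: 21 5-methoxy-2-[(Z)-1-(Ar2)-2-(4-methoxyphenyl)ethenyl]-1,3-bis(methoxymethoxy)benzene
Product: 23 5-methoxy-2-[(Z)-1-(Ar2)-2-(4-methoxyphenyl)ethenyl]benzene-1,3-diol, via bis(trimethylsilyl) ether 22 (not isolated)
Conditions: Me3SiOTf, 2,2'-bipyridyl, MeCN, 0 °C → rt; then H2O; purification on Et3N-deactivated silica
Reagents that add atoms: none
Why: Cleavage of aryl methoxymethyl ethers with Me3SiOTf buffered by 2,2'‑bipyridyl proceeds through the aryl silyl ethers, which hydrolyse on adding water, so the two hydroxyls are released without the protic acid that would close ring 1 without stereocontrol.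

Step 12
Reactants: 23 5-methoxy-2-[(Z)-1-(Ar2)-2-(4-methoxyphenyl)ethenyl]benzene-1,3-diol
Product: 24 (2S,3S)-3-(Ar2)-6-methoxy-2-(4-methoxyphenyl)-2,3-dihydro-1-benzofuran-4-ol
Conditions: the appropriate enantiomer of the IDPi Brønsted acid [BINOL-derived imidodiphosphorimidate, 3,3'-bis(3,5-bis(trifluoromethyl)phenyl) groups, N-trifluoromethanesulfonyl] (5 mol%), PhMe/CH2Cl2 (4:1), −40 °C
Reagents that add atoms: none
Why: Proposed new method: the strongly acidic, confined imidodiphosphorimidate is expected to bind 23 through hydrogen bonds to the two ring B hydroxyls and to deliver its proton to C3 of the C3=C2 bond inside the chiral anion pocket, giving a C2 cation delocalised into ring C (an O‑methyl para‑quinone methide) as a contact ion pair, after which one ortho‑hydroxyl adds to C2 and forms O1–C2. The closest known reaction types are the imidodiphosphorimidate‑catalysed asymmetric intramolecular hydroalkoxylation of alkenes and chiral phosphoric acid catalysis through para‑quinone‑methide‑type cations generated from 4‑oxystyrenes. Ring 1 closes as a five‑membered ring in a 5‑exo‑trig mode with respect to the quinoid C2=C(ring C) bond, although it is formally 5‑endo with respect to the original alkene, which is why the stepwise cationic path is needed. C3 (S) is set by the catalyst‑chosen face of proton transfer and C2 (S) by closure anti to the ring D substituent on C3, the trans ring also being the thermodynamic one. The step needs productive protonation at C3 and not at C2: protonation at C2 gives a diarylmethyl cation that cannot close a ring and only returns to the alkene, thereby interconverting the E and Z isomers, whereas the C2 cation is trapped at once by the neighbouring hydroxyl at low temperature, so the geometry of 23 does not matter. No choice between the hydroxyls arises because they are related by the local symmetry of ring B, and because ring 2 is remote and already enantiopure the outcome is catalyst‑controlled and a minor ring 1 epimer would be a separable diastereomer.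

Step 13
Reactants: 24 (2S,3S)-3-(Ar2)-6-methoxy-2-(4-methoxyphenyl)-2,3-dihydro-1-benzofuran-4-ol
Product: 25 (2S,3S)-3-(Ar2)-6-methoxy-2-(4-methoxyphenyl)-2,3-dihydro-1-benzofuran-4-yl trifluoromethanesulfonate
Conditions: Tf2O, pyridine, CH2Cl2, −20 → 0 °C
Reagents that add atoms: trifluoromethanesulfonic anhydride, O=S(=O)(OS(=O)(=O)C(F)(F)F)C(F)(F)F
Why: O‑Sulfonylation of the only free phenol with triflic anhydride buffered by pyridine (aryl triflate formation) turns the C4 oxygen into a cross‑coupling handle while the acid‑labile benzylic ethers stay intact.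

Step 14
Reactants: 25 (2S,3S)-3-(Ar2)-6-methoxy-2-(4-methoxyphenyl)-2,3-dihydro-1-benzofuran-4-yl trifluoromethanesulfonate
Product: 27 (2S,3S)-6-acetoxy-2-(4-acetoxyphenyl)-3-[(2R,3R)-7-acetoxy-2-(4-acetoxyphenyl)-3-(3,5-diacetoxyphenyl)-2,3-dihydro-1-benzofuran-5-yl]-2,3-dihydro-1-benzofuran-4-yl trifluoromethanesulfonate, via hexaphenol triflate 26 (not isolated)
Conditions: BBr3 (12 equiv), CH2Cl2, −78 → 0 °C; H2O quench at −78 °C; then Ac2O, pyridine, DMAP (cat.), rt
Reagents that add atoms: acetic anhydride, CC(=O)OC(C)=O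
Why: Lewis acid ether cleavage with BBr3 removes the six O‑methyl groups while the aryl triflate is inert, related trans‑2‑aryl‑2,3‑dihydrobenzofurans are known to survive it, and acetylation of the crude hexaphenol gives an easily purified hexaacetate, the step being placed before the acid‑sensitive Z‑stilbene exists.

Step 15
Reactants: 28 tert-butyl(4-ethynylphenoxy)dimethylsilane
Product: 29 tert-butyldimethyl{4-[(Z)-2-(4,4,5,5-tetramethyl-1,3,2-dioxaborolan-2-yl)ethenyl]phenoxy}silane
Conditions: pinacolborane, [Rh(cod)Cl]2 (1.5 mol%), P(i-Pr)3 (6 mol%), Et3N, cyclohexane, rt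
Reagents that add atoms: pinacolborane, CC1(C)OBOC1(C)C
Why: Rh‑catalysed formal trans‑hydroboration of a terminal alkyne through a vinylidene intermediate gives the (Z)‑alkenylboronate and so fixes the alkene geometry before coupling.

Step 16
Reactants: 27 hexaacetate triflate (full name in step 14); 29 tert-butyldimethyl{4-[(Z)-2-(4,4,5,5-tetramethyl-1,3,2-dioxaborolan-2-yl)ethenyl]phenoxy}silane
Product: 30 (2S,3S)-6-acetoxy-2-(4-acetoxyphenyl)-3-[(2R,3R)-7-acetoxy-2-(4-acetoxyphenyl)-3-(3,5-diacetoxyphenyl)-2,3-dihydro-1-benzofuran-5-yl]-4-{(Z)-2-[4-(tert-butyldimethylsilyloxy)phenyl]ethenyl}-2,3-dihydro-1-benzofuran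
Conditions: Pd(OAc)2 (5 mol%), SPhos (10 mol%), K3PO4, H2O (5 equiv), THF, 45 °C
Reagents that add atoms: none
Why: Suzuki–Miyaura coupling of an aryl triflate with an alkenylboronate proceeds with retention of alkene geometry, the bulky biarylphosphine letting the hindered C4 position react at a temperature at which the Z alkene should not isomerise, and partial loss of acetyl or silyl groups would not matter because step 17 removes them all.

Step 17
Reactants: 30 coupled hexaacetate silyl ether (full name in step 16)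
Product: 31 (2S,3S)-3-[(2R,3R)-3-(3,5-dihydroxyphenyl)-7-hydroxy-2-(4-hydroxyphenyl)-2,3-dihydro-1-benzofuran-5-yl]-2-(4-hydroxyphenyl)-4-[(Z)-2-(4-hydroxyphenyl)ethenyl]-2,3-dihydro-1-benzofuran-6-ol (CNP0172909.2)
Conditions: K2CO3 (cat.), MeOH/THF (degassed), 0 °C → rt; pH 5 buffer work-up
Reagents that add atoms: none
Why: Carbonate‑catalysed methanolysis (transesterification and phenolic silyl ether cleavage) frees all seven phenols under mild basic conditions that neither ionise the benzylic C–O bonds of rings 1 and 2 nor isomerise the Z‑stilbene.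

**Compound list**

1 | 5-bromo-2-hydroxy-3-methoxybenzaldehyde | O=Cc1cc(Br)cc(OC)c1O | starting material
2 | 4-methoxybenzyl chloride | COc1ccc(CCl)cc1 | starting material
3 | 5-bromo-3-methoxy-2-[(4-methoxybenzyl)oxy]benzaldehyde | O=Cc1cc(Br)cc(OC)c1OCc1ccc(OC)cc1 | intermediate
4 | 1-bromo-3,5-dimethoxybenzene | COc1cc(Br)cc(OC)c1 | starting material
5 | 3,5-dimethoxyphenylmagnesium bromide | COc1cc([Mg]Br)cc(OC)c1 | intermediate
6 | rac-{5-bromo-3-methoxy-2-[(4-methoxybenzyl)oxy]phenyl}(3,5-dimethoxyphenyl)methanol | OC(c1cc(OC)cc(OC)c1)c1cc(Br)cc(OC)c1OCc1ccc(OC)cc1 | intermediate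
7 | {5-bromo-3-methoxy-2-[(4-methoxybenzyl)oxy]phenyl}(3,5-dimethoxyphenyl)methanone | O=C(c1cc(OC)cc(OC)c1)c1cc(Br)cc(OC)c1OCc1ccc(OC)cc1 | intermediate
8 | hydrazone of 7 (E/Z mixture) | NN=C(c1cc(OC)cc(OC)c1)c1cc(Br)cc(OC)c1OCc1ccc(OC)cc1 | intermediate
9 | 5-bromo-1-[diazo(3,5-dimethoxyphenyl)methyl]-3-methoxy-2-[(4-methoxybenzyl)oxy]benzene | [N-]=[N+]=C(c1cc(OC)cc(OC)c1)c1cc(Br)cc(OC)c1OCc1ccc(OC)cc1 | intermediate
10 | (2S,3R)-5-bromo-3-(3,5-dimethoxyphenyl)-7-methoxy-2-(4-methoxyphenyl)-2,3-dihydro-1-benzofuran (cis) | Brc1cc(OC)c2c(c1)[C@@H](c1cc(OC)cc(OC)c1)[C@@H](c1ccc(OC)cc1)O2 | intermediate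
11 | (2R,3R)-5-bromo-3-(3,5-dimethoxyphenyl)-7-methoxy-2-(4-methoxyphenyl)-2,3-dihydro-1-benzofuran (trans; Ar2–Br) | Brc1cc(OC)c2c(c1)[C@@H](c1cc(OC)cc(OC)c1)[C@H](c1ccc(OC)cc1)O2 | intermediate
12 | 4-methoxyphenylacetyl chloride | COc1ccc(CC(=O)Cl)cc1 | starting material
13 | N-methoxy-2-(4-methoxyphenyl)-N-methylacetamide | COc1ccc(CC(=O)N(C)OC)cc1 | intermediate
14 | [(2R,3R)-3-(3,5-dimethoxyphenyl)-7-methoxy-2-(4-methoxyphenyl)-2,3-dihydro-1-benzofuran-5-yl]lithium (Ar2–Li) | [Li]c1cc(OC)c2c(c1)[C@@H](c1cc(OC)cc(OC)c1)[C@H](c1ccc(OC)cc1)O2 | intermediate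
15 | 1-(Ar2)-2-(4-methoxyphenyl)ethan-1-one | COc1ccc(CC(=O)c2cc(OC)c3c(c2)[C@@H](c2cc(OC)cc(OC)c2)[C@H](c2ccc(OC)cc2)O3)cc1 | intermediate
16 | 5-methoxybenzene-1,3-diol (5-methoxyresorcinol) | COc1cc(O)cc(O)c1 | starting material
17 | 1-methoxy-3,5-bis(methoxymethoxy)benzene | COCOc1cc(OC)cc(OCOC)c1 | intermediate
18 | [4-methoxy-2,6-bis(methoxymethoxy)phenyl]lithium | [Li]c1c(OCOC)cc(OC)cc1OCOC | intermediate
19 | dichloro[4-methoxy-2,6-bis(methoxymethoxy)phenyl]cerium | Cl[Ce](Cl)c1c(OCOC)cc(OC)cc1OCOC | intermediate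
20 | 1-(Ar2)-1-[4-methoxy-2,6-bis(methoxymethoxy)phenyl]-2-(4-methoxyphenyl)ethan-1-ol (both carbinol epimers) | COc1ccc(CC(O)(c2c(OCOC)cc(OC)cc2OCOC)c2cc(OC)c3c(c2)[C@@H](c2cc(OC)cc(OC)c2)[C@H](c2ccc(OC)cc2)O3)cc1 | intermediate
21 | 5-methoxy-2-[(Z)-1-(Ar2)-2-(4-methoxyphenyl)ethenyl]-1,3-bis(methoxymethoxy)benzene (Z drawn; E isomer may accompany it) | COc1ccc(/C=C(\c2c(OCOC)cc(OC)cc2OCOC)c2cc(OC)c3c(c2)[C@@H](c2cc(OC)cc(OC)c2)[C@H](c2ccc(OC)cc2)O3)cc1 | intermediate
22 | {5-methoxy-2-[(Z)-1-(Ar2)-2-(4-methoxyphenyl)ethenyl]-1,3-phenylene}bis(oxy)bis(trimethylsilane) | COc1ccc(/C=C(\c2c(O[Si](C)(C)C)cc(OC)cc2O[Si](C)(C)C)c2cc(OC)c3c(c2)[C@@H](c2cc(OC)cc(OC)c2)[C@H](c2ccc(OC)cc2)O3)cc1 | intermediate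
23 | 5-methoxy-2-[(Z)-1-(Ar2)-2-(4-methoxyphenyl)ethenyl]benzene-1,3-diol (key-step precursor) | COc1ccc(/C=C(\c2c(O)cc(OC)cc2O)c2cc(OC)c3c(c2)[C@@H](c2cc(OC)cc(OC)c2)[C@H](c2ccc(OC)cc2)O3)cc1 | intermediate
24 | (2S,3S)-3-(Ar2)-6-methoxy-2-(4-methoxyphenyl)-2,3-dihydro-1-benzofuran-4-ol (key-step product) | Oc1cc(OC)cc2c1[C@H](c1cc(OC)c3c(c1)[C@@H](c1cc(OC)cc(OC)c1)[C@H](c1ccc(OC)cc1)O3)[C@@H](c1ccc(OC)cc1)O2 | intermediate
25 | (2S,3S)-3-(Ar2)-6-methoxy-2-(4-methoxyphenyl)-2,3-dihydro-1-benzofuran-4-yl trifluoromethanesulfonate | O=S(=O)(Oc1cc(OC)cc2c1[C@H](c1cc(OC)c3c(c1)[C@@H](c1cc(OC)cc(OC)c1)[C@H](c1ccc(OC)cc1)O3)[C@@H](c1ccc(OC)cc1)O2)C(F)(F)F | intermediate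
26 | (2S,3S)-3-[(2R,3R)-3-(3,5-dihydroxyphenyl)-7-hydroxy-2-(4-hydroxyphenyl)-2,3-dihydro-1-benzofuran-5-yl]-6-hydroxy-2-(4-hydroxyphenyl)-2,3-dihydro-1-benzofuran-4-yl trifluoromethanesulfonate | O=S(=O)(Oc1cc(O)cc2c1[C@H](c1cc(O)c3c(c1)[C@@H](c1cc(O)cc(O)c1)[C@H](c1ccc(O)cc1)O3)[C@@H](c1ccc(O)cc1)O2)C(F)(F)F | intermediate
27 | (2S,3S)-6-acetoxy-2-(4-acetoxyphenyl)-3-[(2R,3R)-7-acetoxy-2-(4-acetoxyphenyl)-3-(3,5-diacetoxyphenyl)-2,3-dihydro-1-benzofuran-5-yl]-2,3-dihydro-1-benzofuran-4-yl trifluoromethanesulfonate | O=S(=O)(Oc1cc(OC(C)=O)cc2c1[C@H](c1cc(OC(C)=O)c3c(c1)[C@@H](c1cc(OC(C)=O)cc(OC(C)=O)c1)[C@H](c1ccc(OC(C)=O)cc1)O3)[C@@H](c1ccc(OC(C)=O)cc1)O2)C(F)(F)F | intermediate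
28 | tert-butyl(4-ethynylphenoxy)dimethylsilane | C#Cc1ccc(O[Si](C)(C)C(C)(C)C)cc1 | starting material
29 | tert-butyldimethyl{4-[(Z)-2-(4,4,5,5-tetramethyl-1,3,2-dioxaborolan-2-yl)ethenyl]phenoxy}silane | CC(C)(C)[Si](C)(C)Oc1ccc(/C=C\B2OC(C)(C)C(C)(C)O2)cc1 | intermediate
30 | (2S,3S)-6-acetoxy-2-(4-acetoxyphenyl)-3-[(2R,3R)-7-acetoxy-2-(4-acetoxyphenyl)-3-(3,5-diacetoxyphenyl)-2,3-dihydro-1-benzofuran-5-yl]-4-{(Z)-2-[4-(tert-butyldimethylsilyloxy)phenyl]ethenyl}-2,3-dihydro-1-benzofuran | CC(C)(C)[Si](C)(C)Oc1ccc(/C=C\c2cc(OC(C)=O)cc3c2[C@H](c2cc(OC(C)=O)c4c(c2)[C@@H](c2cc(OC(C)=O)cc(OC(C)=O)c2)[C@H](c2ccc(OC(C)=O)cc2)O4)[C@@H](c2ccc(OC(C)=O)cc2)O3)cc1 | intermediate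
31 | (2S,3S)-3-[(2R,3R)-3-(3,5-dihydroxyphenyl)-7-hydroxy-2-(4-hydroxyphenyl)-2,3-dihydro-1-benzofuran-5-yl]-2-(4-hydroxyphenyl)-4-[(Z)-2-(4-hydroxyphenyl)ethenyl]-2,3-dihydro-1-benzofuran-6-ol | Oc1ccc(/C=C\c2cc(O)cc3c2[C@H](c2cc(O)c4c(c2)[C@@H](c2cc(O)cc(O)c2)[C@H](c2ccc(O)cc2)O4)[C@@H](c2ccc(O)cc2)O3)cc1 | target

**Step count and risks**

Total step count: 17. Longest linear sequence: 14 steps (1, 2, 3, 4, 5, 6, 8, 10, 11, 12, 13, 14, 16, 17).

Steps most likely to fail:

1. Step 12. Proton transfer may go mainly to C2, so that the unproductive diarylmethyl cation accumulates and feeds oligomerisation. A loosely bound or uncatalysed pathway may close ring 1 without facial control. Reversible reopening of the product under the acid may erode C3. Fallback with known chemistry, setting out from 21 and coming back at 24: asymmetric hydroboration of 21 with monoisopinocampheylborane (THF, −25 °C; then NaOH, H2O2) puts boron on C2 and hydrogen on C3 from the reagent‑chosen face and should give the secondary benzylic alcohol (1R,2S)-2-(Ar2)-1-(4-methoxyphenyl)-2-[4-methoxy-2,6-bis(methoxymethoxy)phenyl]ethan-1-ol F1. HCl in MeOH (0 °C → rt) then removes both methoxymethyl groups and ionises the C2 carbinol to the para‑methoxybenzylic cation, which an ortho‑hydroxyl captures trans to the C3 substituent to give 24. A wrong C3 epimer is a diastereomer, since ring 2 is enantiopure, and is removed by chromatography.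

2. Step 10. The aryl metal may deprotonate the benzyl ketone instead of adding to it, returning 15 after work-up. Fallback, setting out from 15 (with 18 made from 17 as before) and coming back at 21: enolisation is made productive. KHMDS and PhNTf2 (THF, −78 °C) convert 15 into the enol triflate (Z)-1-(Ar2)-2-(4-methoxyphenyl)ethenyl trifluoromethanesulfonate F2. Aryllithium 18 is transmetalated with ZnCl2 to chlorido[4-methoxy-2,6-bis(methoxymethoxy)phenyl]zinc F3. Negishi coupling (Pd(OAc)2, SPhos, THF, 50 °C) joins the two with retention of geometry to give 21.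

3. Step 16. Oxidative addition at the hindered triflate may be slow, the triflate may be hydrolysed under the basic conditions, or the alkene may isomerise from Z to E through palladium hydride species. Fallback, setting out from 27 and coming back at 30: Sonogashira coupling of 27 with alkyne 28 (Pd(PPh3)2Cl2, CuI, n-Bu4NI, Et3N, DMF, 60 °C) gives the diarylalkyne (2S,3S)-6-acetoxy-2-(4-acetoxyphenyl)-3-[(2R,3R)-7-acetoxy-2-(4-acetoxyphenyl)-3-(3,5-diacetoxyphenyl)-2,3-dihydro-1-benzofuran-5-yl]-4-{[4-(tert-butyldimethylsilyloxy)phenyl]ethynyl}-2,3-dihydro-1-benzofuran F4. Cis‑selective semihydrogenation (H2, Pd/CaCO3 poisoned with Pb(OAc)2, quinoline, EtOAc, rt) then gives 30.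

**Further compounds**

F1 | step 12 | (1R,2S)-2-(Ar2)-1-(4-methoxyphenyl)-2-[4-methoxy-2,6-bis(methoxymethoxy)phenyl]ethan-1-ol | COCOc1cc(OC)cc(OCOC)c1[C@H](c1cc(OC)c2c(c1)[C@@H](c1cc(OC)cc(OC)c1)[C@H](c1ccc(OC)cc1)O2)[C@@H](O)c1ccc(OC)cc1
F2 | step 10 | (Z)-1-(Ar2)-2-(4-methoxyphenyl)ethenyl trifluoromethanesulfonate | COc1ccc(/C=C(\OS(=O)(=O)C(F)(F)F)c2cc(OC)c3c(c2)[C@@H](c2cc(OC)cc(OC)c2)[C@H](c2ccc(OC)cc2)O3)cc1
F3 | step 10 | chlorido[4-methoxy-2,6-bis(methoxymethoxy)phenyl]zinc | Cl[Zn]c1c(OCOC)cc(OC)cc1OCOC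
F4 | step 16 | (2S,3S)-6-acetoxy-2-(4-acetoxyphenyl)-3-[(2R,3R)-7-acetoxy-2-(4-acetoxyphenyl)-3-(3,5-diacetoxyphenyl)-2,3-dihydro-1-benzofuran-5-yl]-4-{[4-(tert-butyldimethylsilyloxy)phenyl]ethynyl}-2,3-dihydro-1-benzofuran | CC(C)(C)[Si](C)(C)Oc1ccc(C#Cc2cc(OC(C)=O)cc3c2[C@H](c2cc(OC(C)=O)c4c(c2)[C@@H](c2cc(OC(C)=O)cc(OC(C)=O)c2)[C@H](c2ccc(OC(C)=O)cc2)O4)[C@@H](c2ccc(OC(C)=O)cc2)O3)cc1
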